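## Retrosynthetic overview

1. Locants follow the 11H-dibenzo[b,e][1,4]dioxepin-11-one numbering of the compound names: ring A is the benzoate ring (carbons 1 to 4), ring B the tetraoxygenated ring (carbons 6 to 9). The strategy rests on this feature: the prenyl-bearing carbons 4 and 6 and the chromene-bearing carbon 9 each stand ortho to an oxygen (the oxygens on carbons 3, 7 and 8), and on ring B each of these oxygens has only one free ortho carbon.
2. Key disconnection: the two aryl–prenyl bonds (at carbons 4 and 6), the aryl–vinyl bond at carbon 9 and the pyran O–CMe2 bond are cut together, back to triether 16 (1,1-dimethylallyl ethers on the 3- and 7-oxygens, 1,1-dimethylpropargyl ether on the 8-oxygen, MOM on the 1-oxygen). MOM removal ends the route.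
3. 16 comes from depsidone aldehyde 10: the two free phenols are etherified, the 8-formyl group is turned into the 8-hydroxyl by Baeyer–Villiger oxidation, the alkynes are semihydrogenated, then the 8-hydroxyl is etherified. The 7- and 8-oxygens are thus never free phenols together.
4. 10 comes from diaryl ether 8 by hydrogenolysis and lactonisation; 8 comes from SNAr of ring A phenol 3 on fluoroaldehyde 7, whose formyl group activates the fluoride and later becomes the 8-oxygen.
5. Ring order: rings A and B come from 2,4,6-trihydroxybenzoic acid and 2-fluoro-1,4-dimethoxybenzene; the seven-membered lactone closes in step 8, the pyran in step 13.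

Key step: step 13

Remark: the tertiary propargyl unit is brought in as commercial 3-chloro-3-methylbut-1-yne, which acts as the synthetic equivalent of a carbonate of 2-methylbut-3-yn-2-ol.

## Route

Step 1
Reactants: 1 2,4,6-trihydroxybenzoic acid
Product: 2 benzyl 4-(benzyloxy)-2,6-dihydroxybenzoate
Conditions: BnBr (2.1 equiv), K2CO3 (2.2 equiv), DMF, rt
Reagents that add atoms: benzyl bromide (BrCc1ccccc1)
Why: Williamson-type alkylation in which the carboxylate and the para hydroxyl (the most acidic phenol, not hydrogen-bonded) react while the two ortho hydroxyls stay hydrogen-bonded to the ester, and room temperature avoids decarboxylation.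

Step 2
Reactants: 2 benzyl 4-(benzyloxy)-2,6-dihydroxybenzoate
Product: 3 benzyl 4-(benzyloxy)-2-hydroxy-6-(methoxymethoxy)benzoate
Conditions: MOMCl (1.1 equiv), i-Pr2NEt, CH2Cl2, 0 °C to rt
Reagents that add atoms: chloromethyl methyl ether (COCCl)
Why: Williamson-type mono-etherification of a symmetric diol, selective because once one ortho hydroxyl is capped the other sits in a single strong hydrogen bond to the ester carbonyl and reacts much more slowly.

Step 3
Reactants: 4 2-fluoro-1,4-dimethoxybenzene
Product: 5 4-fluoro-2,5-dimethoxybenzaldehyde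
Conditions: Cl2CHOMe, TiCl4, CH2Cl2, 0 °C; then H2O
Reagents that add atoms: dichloromethyl methyl ether (COC(Cl)Cl); water (O)
Why: Rieche formylation (electrophilic aromatic substitution), expected at the carbon ortho to a methoxy group and para to fluorine, the one position activated by both.

Step 4
Reactants: 5 4-fluoro-2,5-dimethoxybenzaldehyde
Product: 6 4-fluoro-2,5-dihydroxybenzaldehyde
Conditions: BBr3, CH2Cl2, −78 °C to rt; then H2O
Reagents that add atoms: none
Why: Lewis acid-assisted SN2 demethylation of both aryl methyl ethers by BBr3, to which the aldehyde and the aryl fluoride are inert.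

Step 5
Reactants: 6 4-fluoro-2,5-dihydroxybenzaldehyde
Product: 7 2,5-bis(benzyloxy)-4-fluorobenzaldehyde
Conditions: BnBr (2.2 equiv), K2CO3, DMF, 50 °C, under N2
Reagents that add atoms: benzyl bromide (BrCc1ccccc1)
Why: Williamson benzylation of both phenols, which at 50 °C should be far faster than displacement of the fluoride by a phenoxide, the inert atmosphere protecting the hydroquinone from oxidation.

Step 6
Reactants: 3 benzyl 4-(benzyloxy)-2-hydroxy-6-(methoxymethoxy)benzoate; 7 2,5-bis(benzyloxy)-4-fluorobenzaldehyde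
Product: 8 benzyl 4-(benzyloxy)-2-[2,5-bis(benzyloxy)-4-formylphenoxy]-6-(methoxymethoxy)benzoate
Conditions: Cs2CO3, DMSO, 100 °C
Reagents that add atoms: none
Why: Nucleophilic aromatic substitution (addition–elimination) in which the phenoxide of 3 displaces the fluoride para to the formyl group, the known SNAr/Baeyer–Villiger tactic for oxygenated diaryl ethers; MOM ether, benzyl ethers and aldehyde tolerate carbonate base.

Step 7
Reactants: 8 benzyl 4-(benzyloxy)-2-[2,5-bis(benzyloxy)-4-formylphenoxy]-6-(methoxymethoxy)benzoate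
Product: 9 2-(4-formyl-2,5-dihydroxyphenoxy)-4-hydroxy-6-(methoxymethoxy)benzoic acid
Conditions: H2 (1 atm), Pd/C, EtOAc, rt; filtered under argon and used directly
Reagents that add atoms: none
Why: Hydrogenolysis of the three benzyl ethers and the benzyl ester over Pd/C, which in aprotic ethyl acetate at 1 atm should be much faster than reduction of the electron-rich aryl aldehyde, so the reaction is stopped after uptake of four equivalents of hydrogen.

Step 8
Reactants: 9 2-(4-formyl-2,5-dihydroxyphenoxy)-4-hydroxy-6-(methoxymethoxy)benzoic acid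
Product: 10 3,7-dihydroxy-1-(methoxymethoxy)-11-oxo-11H-dibenzo[b,e][1,4]dioxepine-8-carbaldehyde (depsidone with 3-OH, 1-OMOM, 7-OH, 8-CHO)
Conditions: EDC·HCl, DMAP (cat.), CH2Cl2–THF (high dilution), 0 °C to rt
Reagents that add atoms: none
Why: Carbodiimide (Steglich-type) lactonisation in which the activated acid of ring A is held by the diaryl ether next to the ring B hydroxyl ortho to the ether oxygen, so the seven-membered lactone should close in preference to intermolecular acylation, the other ring B hydroxyl being tied up in a hydrogen bond to the formyl group.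

Step 9
Reactants: 10 depsidone aldehyde (3-OH, 1-OMOM, 7-OH, 8-CHO); 11 3-chloro-3-methylbut-1-yne
Product: 12 1-(methoxymethoxy)-3,7-bis[(2-methylbut-3-yn-2-yl)oxy]-11-oxo-11H-dibenzo[b,e][1,4]dioxepine-8-carbaldehyde
Conditions: 11 (3 equiv), DBU, CuCl2·2H2O (cat.), MeCN, 0 °C to rt, under N2
Reagents that add atoms: none
Why: Copper-catalysed propargylic etherification (capture of a copper acetylide-derived tertiary electrophile by phenoxide) of the only two free phenols, the 3- and 7-hydroxyls, under conditions mild enough for the lactone and the aldehyde.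

Step 10
Reactants: 12 bis(1,1-dimethylpropargyl) ether aldehyde
Product: 14 8-hydroxy-1-(methoxymethoxy)-3,7-bis[(2-methylbut-3-yn-2-yl)oxy]-11H-dibenzo[b,e][1,4]dioxepin-11-one, via aryl formate 13 (not isolated)
Conditions: mCPBA, CH2Cl2, 0 °C to rt; then Et3N (cat.), MeOH, 0 °C
Reagents that add atoms: mCPBA (O=C(OO)c1cccc(Cl)c1)
Why: Baeyer–Villiger (Dakin-type) oxidation in which the electron-rich aryl group (ortho alkoxy, para aryloxy) migrates to give the formate, cleaved by mild methanolysis that the hindered lactone should survive; terminal alkynes are not attacked by mCPBA, which is why the oxidation precedes the semihydrogenation.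

Step 11
Reactants: 14 8-hydroxy bis(1,1-dimethylpropargyl) ether
Product: 15 8-hydroxy-1-(methoxymethoxy)-3,7-bis[(2-methylbut-3-en-2-yl)oxy]-11H-dibenzo[b,e][1,4]dioxepin-11-one
Conditions: H2 (1 atm), Lindlar catalyst (Pd on CaCO3 poisoned with Pb(OAc)2), quinoline, EtOAc, rt
Reagents that add atoms: none
Why: Lindlar semihydrogenation of the two terminal alkynes to vinyl groups, the poisoned catalyst reducing the resulting monosubstituted alkenes much more slowly and leaving the aryl ethers and lactone intact.

Step 12
Reactants: 15 8-hydroxy bis(1,1-dimethylallyl) ether; 11 3-chloro-3-methylbut-1-yne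
Product: 16 1-(methoxymethoxy)-3,7-bis[(2-methylbut-3-en-2-yl)oxy]-8-[(2-methylbut-3-yn-2-yl)oxy]-11H-dibenzo[b,e][1,4]dioxepin-11-one (triether)
Conditions: 11 (2 equiv), DBU, CuCl2·2H2O (cat.), MeCN, 0 °C, under N2
Reagents that add atoms: none
Why: The same copper-catalysed propargylic etherification on the last phenol, which has precedent in the propargylation of adjacent catechol hydroxyls of polyhydroxyxanthones to ortho-bis(tertiary) ethers, and 0 °C keeps the allyl ethers from rearranging.

Step 13
Reactants: 16 triether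
Product: 20 1-O-(methoxymethyl) ether of the target (4,6-diprenyl; 2,2-dimethyl-2H-pyran fused at the 8-oxygen and carbon 9), via bis-C-prenyl propargyl ether 17 (not isolated), via o-allenylphenol 18 (not isolated), via o-quinone methide 19 (not isolated)
Conditions: PhNEt2 (degassed), 120 °C then 180 °C, sealed tube
Reagents that add atoms: none
Why: The two aryl 1,1-dimethylallyl ethers (on the 3- and 7-oxygens) undergo chair [3,3] shifts with allyl inversion that place linear prenyl groups on carbon 4 and carbon 6 and enolise to 17; at the higher temperature the aryl 1,1-dimethylpropargyl ether on the 8-oxygen shifts to carbon 9, the allenyl dienone enolises to 18, a 1,5-hydrogen shift gives the (Z)-o-quinone methide 19, and a thermal disrotatory oxa-6π electrocyclisation closes the six-membered pyran through the O–CMe2 bond. The closest known reaction types are the aromatic Claisen rearrangement of aryl 1,1-dimethylallyl ethers to o-prenylphenols and the thermal conversion of aryl 1,1-dimethylpropargyl ethers into 2,2-dimethyl-2H-chromenes. No stereocentre is formed. On ring B the outcome is fixed because carbon 6 and carbon 9 are the only unsubstituted ortho carbons, a shift to them is made irreversible by enolisation, and ring B is not part of a naphthalene-like bicycle whose bond fixation would favour the occupied ortho carbon as it does in xanthones. On ring A the shift must go to carbon 4 and not to carbon 2: the 1-oxygen is a MOM ether, so no hydrogen bond to the lactone carbonyl fixes a double bond between carbons 2 and 3 (the effect that sends allyl groups between the two oxygens in chelated 4-allyloxy-2-hydroxyaryl ketones), and the MOM group, turned away from the lactone carbonyl, shields carbon 2. Diethylaniline keeps the medium basic so that the o-prenylphenols should not cyclise to chromans.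

Step 14
Reactants: 20 1-O-(methoxymethyl) ether of the target
Product: 21 target depsidone CNP0263700.0
Conditions: HCl (3 M aq.), THF–i-PrOH, rt
Reagents that add atoms: none
Why: Acid-catalysed acetal hydrolysis of a MOM ether that is unusually labile because it is ortho to the lactone carbonyl, so dilute acid at room temperature should suffice while the o-prenylphenols, which need stronger acid or heat to cyclise, and the chromene survive.

## Compound list

1 | 2,4,6-trihydroxybenzoic acid | OC(=O)c1c(O)cc(O)cc1O | starting material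
2 | benzyl 4-(benzyloxy)-2,6-dihydroxybenzoate | O=C(OCc1ccccc1)c1c(O)cc(OCc2ccccc2)cc1O | intermediate
3 | benzyl 4-(benzyloxy)-2-hydroxy-6-(methoxymethoxy)benzoate | COCOc1cc(OCc2ccccc2)cc(O)c1C(=O)OCc1ccccc1 | intermediate
4 | 2-fluoro-1,4-dimethoxybenzene | COc1ccc(OC)c(F)c1 | starting material
5 | 4-fluoro-2,5-dimethoxybenzaldehyde | COc1cc(F)c(OC)cc1C=O | intermediate
6 | 4-fluoro-2,5-dihydroxybenzaldehyde | O=Cc1cc(O)c(F)cc1O | intermediate
7 | 2,5-bis(benzyloxy)-4-fluorobenzaldehyde | O=Cc1cc(OCc2ccccc2)c(F)cc1OCc1ccccc1 | intermediate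
8 | benzyl 4-(benzyloxy)-2-[2,5-bis(benzyloxy)-4-formylphenoxy]-6-(methoxymethoxy)benzoate | O=Cc1cc(OCc2ccccc2)c(Oc2cc(OCc3ccccc3)cc(OCOC)c2C(=O)OCc2ccccc2)cc1OCc1ccccc1 | intermediate
9 | 2-(4-formyl-2,5-dihydroxyphenoxy)-4-hydroxy-6-(methoxymethoxy)benzoic acid | O=Cc1cc(O)c(Oc2cc(O)cc(OCOC)c2C(=O)O)cc1O | intermediate
10 | 3,7-dihydroxy-1-(methoxymethoxy)-11-oxo-11H-dibenzo[b,e][1,4]dioxepine-8-carbaldehyde | O=Cc1cc2OC(=O)c3c(OCOC)cc(O)cc3Oc2cc1O | intermediate
11 | 3-chloro-3-methylbut-1-yne | C#CC(C)(C)Cl | starting material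
12 | 1-(methoxymethoxy)-3,7-bis[(2-methylbut-3-yn-2-yl)oxy]-11-oxo-11H-dibenzo[b,e][1,4]dioxepine-8-carbaldehyde | O=Cc1cc2OC(=O)c3c(OCOC)cc(OC(C)(C)C#C)cc3Oc2cc1OC(C)(C)C#C | intermediate
13 | 1-(methoxymethoxy)-3,7-bis[(2-methylbut-3-yn-2-yl)oxy]-11-oxo-11H-dibenzo[b,e][1,4]dioxepin-8-yl formate | O=COc1cc2OC(=O)c3c(OCOC)cc(OC(C)(C)C#C)cc3Oc2cc1OC(C)(C)C#C | intermediate
14 | 8-hydroxy-1-(methoxymethoxy)-3,7-bis[(2-methylbut-3-yn-2-yl)oxy]-11H-dibenzo[b,e][1,4]dioxepin-11-one | Oc1cc2OC(=O)c3c(OCOC)cc(OC(C)(C)C#C)cc3Oc2cc1OC(C)(C)C#C | intermediate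
15 | 8-hydroxy-1-(methoxymethoxy)-3,7-bis[(2-methylbut-3-en-2-yl)oxy]-11H-dibenzo[b,e][1,4]dioxepin-11-one | Oc1cc2OC(=O)c3c(OCOC)cc(OC(C)(C)C=C)cc3Oc2cc1OC(C)(C)C=C | intermediate
16 | 1-(methoxymethoxy)-3,7-bis[(2-methylbut-3-en-2-yl)oxy]-8-[(2-methylbut-3-yn-2-yl)oxy]-11H-dibenzo[b,e][1,4]dioxepin-11-one | C=CC(C)(C)Oc1cc2Oc3cc(OC(C)(C)C=C)cc(OCOC)c3C(=O)Oc2cc1OC(C)(C)C#C | intermediate
17 | 3,7-dihydroxy-1-(methoxymethoxy)-4,6-bis(3-methylbut-2-enyl)-8-[(2-methylbut-3-yn-2-yl)oxy]-11H-dibenzo[b,e][1,4]dioxepin-11-one | CC(C)=CCc1c(O)c(OC(C)(C)C#C)cc2OC(=O)c3c(OCOC)cc(O)c(CC=C(C)C)c3Oc12 | intermediate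
18 | 3,7,8-trihydroxy-1-(methoxymethoxy)-9-(3-methylbuta-1,2-dienyl)-4,6-bis(3-methylbut-2-enyl)-11H-dibenzo[b,e][1,4]dioxepin-11-one | CC(C)=CCc1c(O)c(O)c(C=C=C(C)C)c2OC(=O)c3c(OCOC)cc(O)c(CC=C(C)C)c3Oc12 | intermediate
19 | (Z)-o-quinone methide of 18 (8-oxo, 9-(3-methylbut-2-enylidene)) | CC(C)=CCC1=C(O)C(=O)/C(=C\C=C(C)C)C2=C1Oc1c(CC=C(C)C)c(O)cc(OCOC)c1C(=O)O2 | intermediate
20 | 1-O-(methoxymethyl) ether of the target | CC(C)=CCc1c(O)c2OC(C)(C)C=Cc2c2OC(=O)c3c(OCOC)cc(O)c(CC=C(C)C)c3Oc12 | intermediate
21 | target depsidone CNP0263700.0 | CC(C)=CCc1c(O)c2c(c3c1Oc1c(CC=C(C)C)c(O)cc(O)c1C(=O)O3)C=CC(C)(C)O2 | target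

## Step count and risks

Total step count: 14. Longest linear sequence: 12 steps (steps 3 to 5, then 6 to 14).

**Step 13.** The ring A allyl group may be delivered to both ortho carbons, because the bias between carbon 4 and carbon 2 rests on shielding and analogy and not on a blocked position. The fallback blocks carbon 2 covalently; it sets out from 12 and comes back at 21. Cleavage of the MOM ether of 12 (aq. HCl, THF, rt) gives the 1-hydroxy bis(1,1-dimethylpropargyl) ether aldehyde F1. Its hydrogen-bonded hydroxyl directs bromination (NBS, MeCN, 0 °C) to carbon 2, which is ortho to it, and gives the 2-bromo aldehyde F2. Oxidation under the conditions of step 10 passes through the 2-bromo aryl formate F3 to the 2-bromo 8-hydroxy compound F4. Lindlar reduction as in step 11 gives the 2-bromo bis(1,1-dimethylallyl) ether F5, and propargylation as in step 12 gives the 2-bromo triether F6; the bromine-flanked, hydrogen-bonded 1-hydroxyl should not be alkylated. Heating as in step 13 can then place the ring A prenyl group on carbon 4 only and gives the 2-bromo depsidone F7. Hydrodebromination (Pd(OAc)2, PPh3, HCO2H, Et3N, DMF, 60 °C), which should leave the prenyl and chromene alkenes alone, gives 21.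

**Step 6.** Addition–elimination may be slow, because the phenoxide of 3 is hydrogen-bonded and weakly nucleophilic and the fluoride is flanked by a benzyloxy group; during prolonged heating the phenoxide may instead attack the benzyl ester. The fallback replaces SNAr by a copper-catalysed coupling; it sets out from 3 and comes back at 8. Commercial 4-bromo-2,5-dimethoxybenzaldehyde F8 is demethylated (BBr3, CH2Cl2) to 4-bromo-2,5-dihydroxybenzaldehyde F9 and benzylated (BnBr, K2CO3, DMF) to 2,5-bis(benzyloxy)-4-bromobenzaldehyde F10. Ullmann ether coupling of F10 with 3 (CuI, picolinic acid, K3PO4, DMSO, 90 °C) gives 8 at a lower temperature.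

**Step 12.** Capture of the tertiary propargylic electrophile by the phenoxide next to the 1,1-dimethylallyl ether may be retarded sterically, so that the reagent is lost by elimination or alkyne homocoupling. The fallback builds the pyran ring without a propargyl ether on the 8-oxygen; it sets out from 14 and comes back at 20. Condensation of 14 with 3-methylbut-2-enal (PhB(OH)2, propionic acid, toluene, reflux) forms an o-quinone methide at carbon 9, the only free carbon ortho to the 8-hydroxyl, which closes by oxa-6π electrocyclisation to the chromene bis(1,1-dimethylpropargyl) ether F11. At this temperature the propargyl ethers should rearrange only slowly. Lindlar reduction as in step 11 gives the chromene bis(1,1-dimethylallyl) ether F12, the cis-disubstituted chromene alkene being left alone. Heating as in step 13, now with two allyl shifts only, gives 20.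

Further compounds

F1 | step 13 | 1-hydroxy bis(1,1-dimethylpropargyl) ether aldehyde | O=Cc1cc2OC(=O)c3c(O)cc(OC(C)(C)C#C)cc3Oc2cc1OC(C)(C)C#C
F2 | step 13 | 2-bromo aldehyde | O=Cc1cc2OC(=O)c3c(O)c(Br)c(OC(C)(C)C#C)cc3Oc2cc1OC(C)(C)C#C
F3 | step 13 | 2-bromo aryl formate | O=COc1cc2OC(=O)c3c(O)c(Br)c(OC(C)(C)C#C)cc3Oc2cc1OC(C)(C)C#C
F4 | step 13 | 2-bromo 8-hydroxy compound | Oc1cc2OC(=O)c3c(O)c(Br)c(OC(C)(C)C#C)cc3Oc2cc1OC(C)(C)C#C
F5 | step 13 | 2-bromo bis(1,1-dimethylallyl) ether | Oc1cc2OC(=O)c3c(O)c(Br)c(OC(C)(C)C=C)cc3Oc2cc1OC(C)(C)C=C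
F6 | step 13 | 2-bromo triether | C#CC(C)(C)Oc1cc2OC(=O)c3c(O)c(Br)c(OC(C)(C)C=C)cc3Oc2cc1OC(C)(C)C=C
F7 | step 13 | 2-bromo depsidone | CC(C)=CCc1c(O)c2OC(C)(C)C=Cc2c2OC(=O)c3c(O)c(Br)c(O)c(CC=C(C)C)c3Oc12
F8 | step 6 | 4-bromo-2,5-dimethoxybenzaldehyde | COc1cc(Br)c(OC)cc1C=O
F9 | step 6 | 4-bromo-2,5-dihydroxybenzaldehyde | O=Cc1cc(O)c(Br)cc1O
F10 | step 6 | 2,5-bis(benzyloxy)-4-bromobenzaldehyde | O=Cc1cc(OCc2ccccc2)c(Br)cc1OCc1ccccc1
F11 | step 12 | chromene bis(1,1-dimethylpropargyl) ether | C#CC(C)(C)Oc1cc2Oc3cc(OC(C)(C)C#C)cc(OCOC)c3C(=O)Oc2c2C=CC(C)(C)Oc12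
F12 | step 12 | chromene bis(1,1-dimethylallyl) ether | C=CC(C)(C)Oc1cc2Oc3cc(OC(C)(C)C=C)cc(OCOC)c3C(=O)Oc2c2C=CC(C)(C)Oc12
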